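Atom labels C1–C15 and O5/O6 refer to the target numbering defined in the first section; plain numbers 1–22 are compounds.

## Analysis of the target

Numbering used throughout: ring A is the cycloheptanone C1 (quaternary carbinol)–C5 (CH–O-acyl)–C6 (CH–O-lactone)–C7 (ring-fusion CH)–C8 (CH2)–C9 (C=O)–C10 (CH–CH3, methyl = C14); ring B is the α-methylene-γ-lactone O6–C6–C7–C11(=C13H2)–C12(=O); C2(=O)–C3=C4–C15 is the (E)-but-2-enoyl group on C1, and O5 carries the (S)-2-methylbutanoyl group. The five ring stereocentres are contiguous (C10–C1–C5–C6–C7; 1S,5S,6R,7S,10R): the C10 methyl, the C1 hydroxyl, O6 and C11 lie on one face (α), O5 and the C1 acyl group on the other (β), so the lactone is cis-fused, C5/C6 are trans-dioxygenated and the C1/C5 oxygens are trans. C1 is fully substituted and is the centre of four contiguous oxygenated carbons, C2–C1–C5–C6. Sensitive groups are two Michael acceptors (C11=C13, C3=C4), a tertiary α-ketol (acyloin shift), a β-ketol C9–C10–C1 (retro-aldol), an epimerisable C10–H and ester α-centre, and an ester next to hydroxyls (acyl migration), so strong base and late enolate chemistry are excluded. The difficulty is the saturated seven-membered ring with five stereocentres and no ring alkene left as a handle. The feature that suggests the strategy: C9 is a carbonyl flanked by C8H2 and C10H, C1 carries a carboxyl-level carbon (C2), and C6, C7 and C10 are all-cis. Read with C9 as a silyl enol ether (C8=C9) and C1 as the α-carbon of an enoate (C1=C5), ring A is a cyclohepta-1,4-diene of the type formed from a vinylcarbenoid (C2–C1–C5–C6) and a 2-siloxy-1,3-diene (C10–C9–C8–C7) by cyclopropanation/Cope rearrangement, whose boat transition state gives exactly this all-cis triad.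

## Retrosynthetic reasoning

**C2–C3 (side chain).** 22 is cut between C2 and C3, through allylic alcohol 21, to aldehyde 19 and alkenyl bromide 20. The enone is the second Michael acceptor and part of the α-ketol, so it is made last. The forward steps need an alkenyl-metal addition that touches only the aldehyde, then a base-free oxidation.

**O5–acyl.** 19 is cut at the ester C–O bond to aldehyde 17 and anhydride 18. In 17 the C5 hydroxyl is the only secondary alcohol (C1–OH is tertiary, O6 is in the lactone, C2 is already an aldehyde), so no protecting group is needed.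

**Ring B (O6–C12 and C11–C12).** 17 goes back to primary alcohol 16. 16 is cut at both bonds to C12, which gives the ethynyl alcohol 15. The forward reaction is a carbonylative ring closure of the C7 ethynyl group onto O6. The two alkyne carbons become C11 and C13, so the exocyclic methylene comes without lactone-enolate chemistry, and only O6 is cis to the alkyne and five atoms away.

**C1–O and C5–O.** 15 comes from 14 by desilylation. 14 is cut at C1–OH back to the β-epoxide 13, and 13 to the allylic alcohol 12. Both forward steps follow the substrate bias: the β face of C1=C5 is the open one (C6–O, C7–C and C10–CH3 are all α), and hydrolytic opening of a trisubstituted epoxide occurs at the tertiary carbon (C1) with inversion. That puts the C1 hydroxyl α and leaves O5 β, as required.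

**C2 oxidation level.** 12 comes from ester 11 by reduction. C2 is an ester in 11 because the carbenoid of the key step needs an acceptor group.

**Ring A (C1–C10 and C6–C7; key).** 11 is cut at C6–C7 (retro-Cope) to the cis-divinylcyclopropane 10. 10 is the C1 epimer of cyclopropane 9, which is cut at C1–C10 and C1–C9 to diene 4 and vinyldiazoacetate 8. This one disconnection removes the seven-membered ring and the C6, C7 and C10 stereocentres, and leaves two achiral four-carbon chains. It also delivers C9 at the ketone level, C2 at the carboxyl level and the C1=C5 alkene needed for the two remaining centres. The forward reaction has to select the enol-ether π bond of 4, fix C10 by catalyst control, and pass through the cis isomer 10.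

**Fragments.** 4 comes from enynone 3 by enol silylation, and 3 from aldehyde 1 and phosphonate 2 by olefination. The alkynyl group is chosen because it has no γ-hydrogen, is inert to the carbenoid and carries C11/C13. 8 comes from the diazo aldol 7 by dehydration, and 7 from aldehyde 5 and diazoacetate 6.

## Alternatives that were turned down

**Alternative 1:** (textbook) Disconnection at C5=C6 by ring-closing metathesis, with the lactone annulated afterwards. The forward key step would close an acyclic 1,8-diene with a ruthenium carbene to cycloheptenone A1, followed by dioxygenation of C5=C6, lactonisation and α-methylenation. It was turned down because the ring closure sets no stereocentre. C1 (a ketone-type aldol with weak facial control), C10 and C7 would each need their own event in an open chain. The alkene to be closed sits next to the quaternary C1 carbinol. After closure the route still needs a face-differentiated trans-dioxygenation and a base-mediated α-methylenation beside the C9 ketone. The step count would clearly exceed that of the chosen route.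

**Alternative 2:** Disconnection at C1–C10 by intramolecular aldol addition of the C9 ethyl ketone to the C1 carbonyl of a vicinal diketone, seco-diketone A2. It was turned down on mechanism. The C8 enolate closes a five-membered ring onto C1 (C8–C7–C6–C5–C1) faster than the C10 enolate closes the seven-membered one. C5–H of A2 is α to the diketone and β to O6, so enolisation expels the lactone oxygen. C1 and C10 would form under reversible conditions with no controlling element. A2 already contains C5, C6 and C7, so it is hardly simpler than the product.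

**Alternative 3:** Disconnection at C1–C10 and C7–C8 by (4+3) cycloaddition of an oxyallyl cation (C8–C9–C10) with a 2-substituted furan (C1, C5, C6, C7) to the oxabicycle A3. This places the C9 ketone and a C5=C6 alkene correctly and makes C1 a carbinol carbon. It was turned down because the oxygen bridge ends on C7, where the target has a C–C bond. The bridge would have to be opened by β-elimination and C11 brought in at C7 cis to O6 against the substrate bias. The compact transition state places the C10 methyl trans to the bridge oxygen, opposite to the target. Regiochemistry between two unsymmetrical partners and enantiocontrol are both unsecured, so every centre except C1 would be set later.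

Key step: step 5

Assumption: step 5 is written for whichever enantiomer of the dirhodium prolinate catalyst gives (3S,4S,7R)-11.

## Route

Step 1
Reactants: 1 3-(trimethylsilyl)prop-2-ynal; 2 diethyl (2-oxobutyl)phosphonate
Product: 3 (4E)-7-(trimethylsilyl)hept-4-en-6-yn-3-one
Conditions: LiCl, i-Pr2NEt, MeCN, 0 °C → rt
Reagents that add atoms: none
Why: Horner–Wadsworth–Emmons olefination under Masamune–Roush conditions; the stabilised phosphonate should give the E-enone and the mild base spares the C–Si bond.

Step 2
Reactants: 3 (4E)-7-(trimethylsilyl)hept-4-en-6-yn-3-one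
Product: 4 tert-butyldimethyl{[(2Z,4E)-7-(trimethylsilyl)hepta-2,4-dien-6-yn-3-yl]oxy}silane
Conditions: TBSOTf, Et3N, CH2Cl2, −78 → 0 °C
Reagents that add atoms: tert-butyldimethylsilyl trifluoromethanesulfonate, CC(C)(C)[Si](C)(C)OS(=O)(=O)C(F)(F)F
Why: Soft enolisation/O-silylation; 3 has no γ-hydrogen (the γ-carbon is sp), so only the ethyl CH2 can be deprotonated, and amine/silyl triflate conditions should give the Z enol ether (methyl cis to oxygen).

Step 3
Reactants: 5 [(tert-butyldimethylsilyl)oxy]acetaldehyde; 6 ethyl diazoacetate
Product: 7 ethyl 4-[(tert-butyldimethylsilyl)oxy]-2-diazo-3-hydroxybutanoate (racemic)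
Conditions: DBU (10 mol %), MeCN, 0 °C → rt
Reagents that add atoms: none
Why: Base-catalysed aldol-type addition of the diazoacetate C–H to an aldehyde; the carbinol centre is removed in step 4, so its configuration does not matter.

Step 4
Reactants: 7 ethyl 4-[(tert-butyldimethylsilyl)oxy]-2-diazo-3-hydroxybutanoate
Product: 8 ethyl (3E)-4-[(tert-butyldimethylsilyl)oxy]-2-diazobut-3-enoate
Conditions: POCl3, Et3N, CH2Cl2, 0 °C → rt; used at once
Reagents that add atoms: none
Why: Dehydration of a β-hydroxy-α-diazo ester via its dichlorophosphate is the standard entry to vinyldiazoacetates; elimination can only go towards the CH2–O carbon and should give the E alkene.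

Step 5
Reactants: 4 tert-butyldimethyl{[(2Z,4E)-7-(trimethylsilyl)hepta-2,4-dien-6-yn-3-yl]oxy}silane; 8 ethyl (3E)-4-[(tert-butyldimethylsilyl)oxy]-2-diazobut-3-enoate
Product: 11 ethyl (3S,4S,7R)-3,6-bis[(tert-butyldimethylsilyl)oxy]-7-methyl-4-[(trimethylsilyl)ethynyl]cyclohepta-1,5-diene-1-carboxylate (ring carbons 1–7 of this name = C1, C5, C6, C7, C8, C9, C10), via trans-divinylcyclopropane 9 (not isolated), via cis-divinylcyclopropane 10 (not isolated)
Conditions: Rh2(DOSP)4 (1 mol %, antipode giving the drawn C10 configuration), 4 (2 equiv), hexanes, −40 °C → rt, 8 added over 2 h; then PhMe, 80 °C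
Reagents that add atoms: none
Why: The catalyst turns 8 into a donor/acceptor vinylcarbenoid, which adds by [2+1] carbene transfer to the most electron-rich π bond of 4, the C9=C10 silyl enol ether (the E-enyne alkene and the silyl-capped alkyne are inert to such carbenoids, and 4 offers no allylic or α-oxy methylene C–H for insertion), the chiral catalyst fixing C10; the closest known reaction type is the tandem cyclopropanation/Cope rearrangement (formal [4+3] cycloaddition) of vinyldiazoacetates with 2-siloxy-1,3-dienes. The approach geometry open to a 1,2-disubstituted alkene terminus should place the C10 methyl and the C9 siloxy group cis to the carbenoid vinyl group and so give the trans-divinylcyclopropane 9. The C1–C9 bond of 9 is flanked by a siloxy donor and an ester acceptor and both carbons are allylic, so it should cleave reversibly on warming and epimerise C1 to the cis-divinylcyclopropane 10 without touching C10. 10 then undergoes the [3,3]-sigmatropic divinylcyclopropane rearrangement through the obligatory boat transition state, which closes the seven-membered ring by forming C6–C7 while C1–C9 breaks. C6 and C7 come out cis to each other because both vinyl termini are E, and both cis to the C10 methyl because that methyl is anti to the vinyl groups in 10, so the all-cis C6/C7/C10 triad follows from the one catalyst-controlled centre. The step needs attack at the carbenoid carbon and not at its vinylogous terminus (secured by the bulky E-siloxy group on C6 and the hydrocarbon solvent), attack at the enol ether and not at the other π bonds (electronics), and enantiofacial control (catalyst).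

Step 6
Reactants: 11 ethyl (3S,4S,7R)-3,6-bis[(tert-butyldimethylsilyl)oxy]-7-methyl-4-[(trimethylsilyl)ethynyl]cyclohepta-1,5-diene-1-carboxylate
Product: 12 {(3S,4S,7R)-3,6-bis[(tert-butyldimethylsilyl)oxy]-7-methyl-4-[(trimethylsilyl)ethynyl]cyclohepta-1,5-dien-1-yl}methanol
Conditions: DIBAL-H (2.5 equiv), CH2Cl2, −78 °C; Rochelle salt work-up
Reagents that add atoms: none
Why: 1,2-Reduction of the conjugated ester to the allylic alcohol (C2); silyl ethers, the silyl enol ether and the alkynylsilane are inert to DIBAL-H at this temperature.

Step 7
Reactants: 12 {(3S,4S,7R)-3,6-bis[(tert-butyldimethylsilyl)oxy]-7-methyl-4-[(trimethylsilyl)ethynyl]cyclohepta-1,5-dien-1-yl}methanol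
Product: 13 β-epoxy alcohol: 12 with an oxirane across C1–C5, its oxygen on the face opposite to the C6 silyloxy, C7 alkynyl and C10 methyl groups
Conditions: Ti(Oi-Pr)4 (10 mol %), L-(+)-diethyl tartrate (12 mol %), t-BuOOH, 4 Å MS, CH2Cl2, −20 °C
Reagents that add atoms: tert-butyl hydroperoxide, CC(C)(C)OO
Why: Sharpless asymmetric epoxidation of a 2,3-disubstituted primary allylic alcohol; L-(+)-tartrate delivers oxygen to the β face of C1=C5, which is also the face free of the three α substituents, so reagent and substrate control are matched, and the silyl enol ether, which has no directing hydroxyl, should be left.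

Step 8
Reactants: 13 β-epoxy alcohol
Product: 14 5-[(tert-butyldimethylsilyl)oxy]-3,4-dihydroxy-3-(hydroxymethyl)-2-methyl-6-[(trimethylsilyl)ethynyl]cycloheptan-1-one (C1–OH α, C5–OH β, C6–OTBS α, C7 alkynyl α, C10 methyl α)
Conditions: 0.1 M aq. HClO4, THF, 0 °C → rt
Reagents that add atoms: water, O
Why: Acid-catalysed hydrolytic opening of a trisubstituted 2,3-epoxy alcohol occurs at the tertiary carbon with inversion, so water enters C1 from the α face while the epoxide oxygen stays on C5 (β), which gives the trans C1/C5 diol of the target; the same medium hydrolyses the silyl enol ether to the C9 ketone, at a stage where C10 is no longer allylic.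

Step 9
Reactants: 14 silylated triol ketone
Product: 15 6-ethynyl-3,4,5-trihydroxy-3-(hydroxymethyl)-2-methylcycloheptan-1-one (configuration at C1, C5, C6, C7, C10 as in 22)
Conditions: TBAF, AcOH (1:1), THF, 0 °C → rt
Reagents that add atoms: none
Why: Fluoride cleaves the C6 silyl ether and the C–Si bond of the alkynylsilane; buffering with acetic acid keeps the medium non-basic so that the C9/C1 β-ketol should not undergo retro-aldol cleavage.

Step 10
Reactants: 15 ethynyl tetraol ketone
Product: 16 7,8-dihydroxy-7-(hydroxymethyl)-6-methyl-3-methylidenehexahydro-2H-cyclohepta[b]furan-2,5-dione (cis-fused α-methylene lactone; configuration as in 22)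
Conditions: PdCl2 (10 mol %), thiourea (10 mol %), CO (1 atm), acetone, 50 °C
Reagents that add atoms: carbon monoxide, [C-]#[O+]
Why: Palladium-catalysed cyclocarbonylation of a homopropargylic alcohol (alkoxycarbonyl-palladium at O6, syn insertion of the alkyne, protonolysis) builds C12 and the C11=C13 alkene in one neutral step; only O6 is cis to the ethynyl group and positioned for a five-membered ring, so only the cis-fused γ-lactone can form.

Step 11
Reactants: 16 α-methylene lactone triol
Product: 17 7,8-dihydroxy-6-methyl-3-methylidene-2,5-dioxooctahydro-2H-cyclohepta[b]furan-7-carbaldehyde (C2 aldehyde; configuration as in 22)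
Conditions: TEMPO (10 mol %), NCS, Bu4NCl (10 mol %), CH2Cl2/aq. NaHCO3–K2CO3 (pH 8.6), 0 °C
Reagents that add atoms: none
Why: Oxoammonium oxidation is selective for the primary C2 alcohol over the hindered secondary C5 and tertiary C1 alcohols, stops at the aldehyde, and should not cleave the 1,2-diol units as a hypervalent iodine co-oxidant could.

Step 12
Reactants: 17 dihydroxy aldehyde; 18 (2S)-2-methylbutanoic anhydride
Product: 19 the C5 (2S)-2-methylbutanoate of 17
Conditions: DMAP (0.3 equiv), Et3N, CH2Cl2, 0 °C → rt
Reagents that add atoms: none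
Why: DMAP-catalysed acylation of the only secondary hydroxyl (C5); the tertiary C1 hydroxyl should not react, and the anhydride transfers the acyl group without a ketene pathway, so its α-centre is kept.

Step 13
Reactants: 19 ester aldehyde; 20 (1E)-1-bromoprop-1-ene
Product: 21 the C2 allylic alcohol, 19 with CH(OH)–CH=CH–CH3 (E) in place of CHO (both C2 epimers)
Conditions: CrCl2 (6 equiv), NiCl2 (2 mol %), DMSO, rt
Reagents that add atoms: none
Why: Nozaki–Hiyama–Kishi reaction; the alkenylchromium(III) species adds to the aldehyde only (ketone, lactone, ester and the α-methylene group are tolerated) with retention of the E geometry, and the new C2 centre is oxidised in step 14.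

Step 14
Reactants: 21 allylic alcohol
Product: 22 CNP0153197.2 (target)
Conditions: IBX, DMSO, rt
Reagents that add atoms: none
Why: IBX oxidises the secondary allylic alcohol of the 1,2-diol to the α-hydroxy enone without glycol cleavage and without base, which protects C10, the β-ketol and the ester α-centre.

## Compound list

1 | 3-(trimethylsilyl)prop-2-ynal | C[Si](C)(C)C#CC=O | starting material
2 | diethyl (2-oxobutyl)phosphonate | CCC(=O)CP(=O)(OCC)OCC | starting material
3 | (4E)-7-(trimethylsilyl)hept-4-en-6-yn-3-one | CCC(=O)/C=C/C#C[Si](C)(C)C | intermediate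
4 | tert-butyldimethyl{[(2Z,4E)-7-(trimethylsilyl)hepta-2,4-dien-6-yn-3-yl]oxy}silane | C/C=C(\O[Si](C)(C)C(C)(C)C)/C=C/C#C[Si](C)(C)C | intermediate
5 | [(tert-butyldimethylsilyl)oxy]acetaldehyde | CC(C)(C)[Si](C)(C)OCC=O | starting material
6 | ethyl diazoacetate | CCOC(=O)C=[N+]=[N-] | starting material
7 | ethyl 4-[(tert-butyldimethylsilyl)oxy]-2-diazo-3-hydroxybutanoate (racemic) | CCOC(=O)C(=[N+]=[N-])C(O)CO[Si](C)(C)C(C)(C)C | intermediate
8 | ethyl (3E)-4-[(tert-butyldimethylsilyl)oxy]-2-diazobut-3-enoate | CCOC(=O)C(=[N+]=[N-])/C=C/O[Si](C)(C)C(C)(C)C | intermediate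
9 | ethyl (1R,2R,3R)-2-[(tert-butyldimethylsilyl)oxy]-1-{(E)-2-[(tert-butyldimethylsilyl)oxy]ethenyl}-3-methyl-2-[(1E)-4-(trimethylsilyl)but-1-en-3-yn-1-yl]cyclopropane-1-carboxylate (alkenyl groups trans) | CCOC(=O)[C@]1(/C=C/O[Si](C)(C)C(C)(C)C)[C@@H](C)[C@]1(O[Si](C)(C)C(C)(C)C)/C=C/C#C[Si](C)(C)C | intermediate (not isolated)
10 | ethyl (1S,2R,3R)-2-[(tert-butyldimethylsilyl)oxy]-1-{(E)-2-[(tert-butyldimethylsilyl)oxy]ethenyl}-3-methyl-2-[(1E)-4-(trimethylsilyl)but-1-en-3-yn-1-yl]cyclopropane-1-carboxylate (alkenyl groups cis, methyl trans to both) | CCOC(=O)[C@@]1(/C=C/O[Si](C)(C)C(C)(C)C)[C@@H](C)[C@]1(O[Si](C)(C)C(C)(C)C)/C=C/C#C[Si](C)(C)C | intermediate (not isolated)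
11 | ethyl (3S,4S,7R)-3,6-bis[(tert-butyldimethylsilyl)oxy]-7-methyl-4-[(trimethylsilyl)ethynyl]cyclohepta-1,5-diene-1-carboxylate | CC(C)(C)[Si](C)(C)O[C@@H]1[C@H](C#C[Si](C)(C)C)C=C(O[Si](C)(C)C(C)(C)C)[C@H](C)C(C(=O)OCC)=C1 | intermediate
12 | {(3S,4S,7R)-3,6-bis[(tert-butyldimethylsilyl)oxy]-7-methyl-4-[(trimethylsilyl)ethynyl]cyclohepta-1,5-dien-1-yl}methanol | CC(C)(C)[Si](C)(C)O[C@@H]1[C@H](C#C[Si](C)(C)C)C=C(O[Si](C)(C)C(C)(C)C)[C@H](C)C(CO)=C1 | intermediate
13 | β-epoxy alcohol: 12 with an oxirane across C1–C5, oxygen anti to the C6 silyloxy, C7 alkynyl and C10 methyl groups | CC(C)(C)[Si](C)(C)O[C@@H]1[C@H](C#C[Si](C)(C)C)C=C(O[Si](C)(C)C(C)(C)C)[C@H](C)[C@@]2(CO)O[C@@H]12 | intermediate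
14 | 5-[(tert-butyldimethylsilyl)oxy]-3,4-dihydroxy-3-(hydroxymethyl)-2-methyl-6-[(trimethylsilyl)ethynyl]cycloheptan-1-one (ring configuration as in 22) | CC(C)(C)[Si](C)(C)O[C@@H]1[C@H](C#C[Si](C)(C)C)CC(=O)[C@H](C)[C@@](O)(CO)[C@H]1O | intermediate
15 | 6-ethynyl-3,4,5-trihydroxy-3-(hydroxymethyl)-2-methylcycloheptan-1-one (ring configuration as in 22) | O[C@@H]1[C@H](C#C)CC(=O)[C@H](C)[C@@](O)(CO)[C@H]1O | intermediate
16 | 7,8-dihydroxy-7-(hydroxymethyl)-6-methyl-3-methylidenehexahydro-2H-cyclohepta[b]furan-2,5-dione (configuration as in 22) | C=C1C(=O)O[C@@H]2[C@H]1CC(=O)[C@H](C)[C@@](O)(CO)[C@H]2O | intermediate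
17 | 7,8-dihydroxy-6-methyl-3-methylidene-2,5-dioxooctahydro-2H-cyclohepta[b]furan-7-carbaldehyde (configuration as in 22) | C=C1C(=O)O[C@@H]2[C@H]1CC(=O)[C@H](C)[C@@](O)(C=O)[C@H]2O | intermediate
18 | (2S)-2-methylbutanoic anhydride | CC[C@H](C)C(=O)OC(=O)[C@@H](C)CC | starting material
19 | C5 (2S)-2-methylbutanoate of 17 | C=C1C(=O)O[C@@H]2[C@H]1CC(=O)[C@H](C)[C@@](O)(C=O)[C@H]2OC(=O)[C@@H](C)CC | intermediate
20 | (1E)-1-bromoprop-1-ene | C/C=C/Br | starting material
21 | C2 allylic alcohol: 19 with (2E)-1-hydroxybut-2-en-1-yl on C1 in place of the formyl group (both C2 epimers) | C=C1C(=O)O[C@@H]2[C@H]1CC(=O)[C@H](C)[C@@](O)(C(O)/C=C/C)[C@H]2OC(=O)[C@@H](C)CC | intermediate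
22 | CNP0153197.2 | C=C1C(=O)O[C@@H]2[C@H]1CC(=O)[C@H](C)[C@@](O)(C(=O)/C=C/C)[C@H]2OC(=O)[C@@H](C)CC | target

## Step count and risk

Total: 14 steps. Longest linear sequence: 12 steps (steps 1, 2, 5–14; the branch through steps 3 and 4 is equally long).

**Step 5 (key step).** Four processes could fail. The enol ether may attack the vinylogous terminus (C6) of the carbenoid, or an open zwitterion may collapse to five-membered rings. Carbene transfer to the trisubstituted enol ether may be too slow, so that the diazo ester is lost to carbene dimerisation or pyrazole formation. The C1 epimerisation of 9 may be slower than ring opening of the donor–acceptor cyclopropane. Enantiofacial selectivity may be low, because the approach model for this catalyst family was developed for terminal alkenes.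

Fallback: it sets out from 4 and returns at 10, and builds the divinylcyclopropane in stages by known reactions. A copper(I)–bis(oxazoline)-catalysed cyclopropanation of 4 with 6 gives the siloxycyclopropane ester F1; small acceptor carbenoids add readily to trisubstituted silyl enol ethers. Deprotonation of F1 at C1 with LDA at −78 °C and addition of the enolate to 5 gives the aldol adduct F2. Mesylation and elimination (MsCl, Et3N, then DBU) towards the CH2–O carbon gives 9 and 10, which converge on 11 on warming as in step 5.

**Step 8.** Opening with partial cationic character may give some retention at C1 (cis-diol) or loss of the C10 proton. If the enol ether hydrolyses before the epoxide opens, the β,γ-epoxy ketone may isomerise to a γ-hydroxy enone.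

Fallback: it sets out from 13 and returns at 14, and uses intramolecular delivery, which enforces inversion at C1. The primary alcohol is converted into the tert-butyl carbonate F3 (Boc2O, DMAP). BF3·OEt2 at −40 °C triggers 5-exo attack of the carbonate carbonyl on C1 and gives the cyclic carbonate F4 with the free β-hydroxyl at C5. Methanolysis (K2CO3, MeOH), with C9 still masked so that no retro-aldol is possible, gives the triol enol ether F5. Dilute HCl in THF then hydrolyses the enol ether to 14.

**Step 10.** The polyol or the ketone hemiketals may slow the alkoxycarbonyl-palladium pathway, and alkyne hydration or an oxidative carbonylation manifold may compete.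

Fallback: it sets out from 15 and returns at 16, and changes the mechanism to oxidative addition. Markovnikov hydroiodination of the alkyne (NaI, TMSCl, H2O, MeCN) gives the 2-iodoalkene F6. Carbonylative lactonisation of F6 (Pd(PPh3)4 cat., CO 1 atm, i-Pr2NEt, MeCN, 50 °C) then gives 16.

**Step 12.** Acylation of the C5 hydroxyl, which is flanked by the quaternary C1, may be slow. Under forcing conditions acylal formation at the aldehyde, retro-aldol of the β-hydroxy aldehyde or erosion of the acyl α-centre could follow.

Fallback: it sets out from 17 and returns at 22, and moves the acylation to the end, where no aldehyde is present. Nozaki–Hiyama–Kishi addition of 20 to 17 gives the triol F7. MnO2 oxidises only the allylic alcohol and gives the hydroxy enone F8. Acylation of the single secondary hydroxyl of F8 with 18 and DMAP gives 22.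

## Further compounds

F1 | step 5 | ethyl 2-[(tert-butyldimethylsilyl)oxy]-3-methyl-2-[(1E)-4-(trimethylsilyl)but-1-en-3-yn-1-yl]cyclopropane-1-carboxylate (C2 and C3 as in 10, both C1 epimers) | CCOC(=O)C1[C@@H](C)[C@]1(O[Si](C)(C)C(C)(C)C)/C=C/C#C[Si](C)(C)C
F2 | step 5 | ethyl 2-[(tert-butyldimethylsilyl)oxy]-1-{2-[(tert-butyldimethylsilyl)oxy]-1-hydroxyethyl}-3-methyl-2-[(1E)-4-(trimethylsilyl)but-1-en-3-yn-1-yl]cyclopropane-1-carboxylate (C2 and C3 as in 10, epimers at C1 and the carbinol) | CCOC(=O)C1(C(O)CO[Si](C)(C)C(C)(C)C)[C@@H](C)[C@]1(O[Si](C)(C)C(C)(C)C)/C=C/C#C[Si](C)(C)C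
F3 | step 8 | tert-butyl carbonate of the primary hydroxyl of 13 | CC(C)(C)[Si](C)(C)O[C@@H]1[C@H](C#C[Si](C)(C)C)C=C(O[Si](C)(C)C(C)(C)C)[C@H](C)[C@@]2(COC(=O)OC(C)(C)C)O[C@@H]12
F4 | step 8 | cyclic carbonate across the C1 and C2 oxygens with free β-hydroxyl at C5, silyl enol ether retained | CC(C)(C)[Si](C)(C)O[C@@H]1[C@H](C#C[Si](C)(C)C)C=C(O[Si](C)(C)C(C)(C)C)[C@H](C)[C@@]2(COC(=O)O2)[C@H]1O
F5 | step 8 | triol silyl enol ether (14 with C9 still as its tert-butyldimethylsilyl enol ether, C8=C9) | CC(C)(C)[Si](C)(C)O[C@@H]1[C@H](C#C[Si](C)(C)C)C=C(O[Si](C)(C)C(C)(C)C)[C@H](C)[C@@](O)(CO)[C@H]1O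
F6 | step 10 | 3,4,5-trihydroxy-3-(hydroxymethyl)-6-(1-iodoethenyl)-2-methylcycloheptan-1-one (configuration as in 15) | O[C@@H]1[C@H](C(I)=C)CC(=O)[C@H](C)[C@@](O)(CO)[C@H]1O
F7 | step 12 | 21 without the C5 acyl group (free C5 hydroxyl, both C2 epimers) | C=C1C(=O)O[C@@H]2[C@H]1CC(=O)[C@H](C)[C@@](O)(C(O)/C=C/C)[C@H]2O
F8 | step 12 | 22 without the C5 acyl group (free C5 hydroxyl) | C=C1C(=O)O[C@@H]2[C@H]1CC(=O)[C@H](C)[C@@](O)(C(=O)/C=C/C)[C@H]2O
A1 | alternative 1 | methyl 5-(2-tert-butoxy-2-oxoethyl)-1-hydroxy-2-methyl-3-oxocyclohept-6-ene-1-carboxylate (C1, C7, C10 configured as in 22) | [C@@H]1(CC(=O)OC(C)(C)C)CC(=O)[C@H](C)[C@@](O)(C(=O)OC)C=C1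
A2 | alternative 2 | seco-diketone: the α-methylene lactone carrying a 2-oxobutyl group on C7 and, on C6, a CH[O-(2S)-2-methylbutanoyl]–C(=O)–C(=O)–CH=CH–CH3 chain (C5, C6, C7 as in 22) | C=C1C(=O)O[C@H]([C@H]1CC(=O)CC)[C@H](OC(=O)[C@@H](C)CC)C(=O)C(=O)/C=C/C
A3 | alternative 3 | 1-{[(tert-butyldimethylsilyl)oxy]methyl}-2-methyl-8-oxabicyclo[3.2.1]oct-6-en-3-one (racemic, one enantiomer drawn, methyl trans to the oxygen bridge) | O1[C@H]2C=C[C@]1(CO[Si](C)(C)C(C)(C)C)[C@H](C)C(=O)C2
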